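**Oblongifolin B by enantioselective dearomative annulation of a diprenyl acylphloroglucinol**

- Cuts, in retrosynthetic order: the two catechol O–Si bonds and the enol O–CH3 bond; the geranyl C1′–C2′ bond (C7–CH2 to the vinyl carbon), an sp3–sp2 Negishi bond; then C1–C8 and C5–C6 together, which opens ring C1–C9–C5–C6–C7–C8.
- Enabling feature: ring C1–C2–C3–C4–C5–C9 carries oxygen on C2, C4 and C9, the aroyl group on C3 and a prenyl group on each bridgehead, so it is a dearomatized 3,5-diprenyl-2,4,6-trihydroxybenzophenone. The bridge C6–C7–C8 (CH2–CH–CMe2) is the chain of the enal Me2C=C(CHO)CH2OAc, electrophilic at both ends, laid across the two prenyl-bearing carbons.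
- Forward: the phloroglucinol ring is bought, aroylated and C-prenylated twice as a flat arene. One annulation dearomatizes it and closes the second six-membered ring. The C7 formyl group becomes CH2I, the geranyl chain is joined last, and two deprotections finish.
- Stereochemistry: C1 and C5 arise together in the annulation (a chiral ammonium ion pair chooses the face for the first bond, the tether forces cis bridging). C7 comes from thermodynamic equilibration of the formyl group to exo. The E alkene comes from syn-carboalumination and a stereoretentive coupling.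

Key step: step 10

Conventions: the bicyclo[3.3.1]nonane is numbered with C1/C5 as bridgeheads, C9 the bridging ketone, C8 the CMe2 carbon next to C1, C7 the side-chain carbon and C6 the CH2 next to C5. The enol is drawn as 4-hydroxy-2-oxo. "Exo" at C7 means equatorial on the chair ring C1–C9–C5–C6–C7–C8, pointing away from the C2–C3–C4 bridge. In this numbering and tautomer the target is (1S,5S,7R).

Assumption: of the two pseudo-enantiomeric catalysts (cinchonidine- or cinchonine-derived), the one that leads to the bridgehead configuration of the target is used. The cinchonidinium salt is written; a test reaction with assignment of the product would settle the choice.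

Remark: the carbinol of step 3 is racemic and its stereocentre is removed in step 4. The carbinol carbon of the adamantane intermediate of step 10 is left undefined because the retro-aldol erases it.

**Route**

Step 1
Reactants: 1 phloroglucinol
Product: 2 1,3,5-tris(methoxymethoxy)benzene
Conditions: NaH, MOMCl, DMF, 0 °C to rt
Reagents that add atoms: chloromethyl methyl ether (MOMCl), COCCl
Why: Threefold Williamson O-alkylation of the sodium phenoxides with the hard electrophile MOMCl gives the tris-acetal, whose OMOM groups later direct ring lithiation and come off with mild acid.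

Step 2
Reactants: 3 3,4-dihydroxybenzaldehyde
Product: 4 3,4-bis(triisopropylsilyloxy)benzaldehyde
Conditions: TIPSCl, imidazole, DMAP (cat.), DMF, rt to 40 °C
Reagents that add atoms: chlorotriisopropylsilane (TIPSCl), CC(C)[Si](Cl)(C(C)C)C(C)C
Why: Imidazole-promoted silylation of both phenols; TIPS is chosen because aryl TIPS ethers tolerate aryllithium reagents, dilute methanolic acid and water-free amidine or amide bases, and are cleaved at the end by fluoride.

Step 3
Reactants: 2 1,3,5-tris(methoxymethoxy)benzene; 4 3,4-bis(triisopropylsilyloxy)benzaldehyde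
Product: 6 [3,4-bis(triisopropylsilyloxy)phenyl][2,4,6-tris(methoxymethoxy)phenyl]methanol (racemic), via aryllithium 5 (not isolated)
Conditions: n-BuLi, THF, 0 °C; then 4, −78 °C to 0 °C; aq. NH4Cl
Reagents that add atoms: none
Why: Directed ortho-metalation at the ring position flanked by two OMOM groups gives aryllithium 5, which undergoes 1,2-addition to the non-enolizable aldehyde.

Step 4
Reactants: 6 [3,4-bis(triisopropylsilyloxy)phenyl][2,4,6-tris(methoxymethoxy)phenyl]methanol
Product: 7 [3,4-bis(triisopropylsilyloxy)phenyl][2,4,6-tris(methoxymethoxy)phenyl]methanone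
Conditions: Dess–Martin periodinane, NaHCO3, CH2Cl2, rt
Reagents that add atoms: none
Why: Dess–Martin oxidation of the doubly benzylic secondary alcohol under buffered, neutral conditions should leave the acetals and silyl ethers untouched.

Step 5
Reactants: 7 [3,4-bis(triisopropylsilyloxy)phenyl][2,4,6-tris(methoxymethoxy)phenyl]methanone
Product: 8 [3,4-bis(triisopropylsilyloxy)phenyl](2,4,6-trihydroxyphenyl)methanone
Conditions: HCl (1.25 M in MeOH), rt
Reagents that add atoms: none
Why: Acid-catalysed acetal methanolysis transfers the three MOM groups to methanol, while the bulky aryl TIPS ethers, far more stable to acid than to base, should persist at room temperature.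

Step 6
Reactants: 8 [3,4-bis(triisopropylsilyloxy)phenyl](2,4,6-trihydroxyphenyl)methanone; 9 prenyl bromide (1-bromo-3-methylbut-2-ene, about 2 equiv)
Product: 10 [3,4-bis(triisopropylsilyloxy)phenyl][2,4,6-trihydroxy-3,5-bis(3-methylbut-2-enyl)phenyl]methanone
Conditions: DBU, THF, 0 °C to rt
Reagents that add atoms: none
Why: The acylphloroglucinol is a vinylogous acid whose amidinium-paired anion is C-allylated by the soft bromide at both free ring positions (twofold C-prenylation of an ambident phenoxide); the water-free base spares the silyl ethers and the stoichiometry limits over-alkylation.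

Step 7
Reactants: 11 diethyl 2-(propan-2-ylidene)malonate
Product: 12 2-(propan-2-ylidene)propane-1,3-diol
Conditions: i-Bu2AlH, CH2Cl2, −78 °C to 0 °C; aq. KNaC4H4O6 (potassium sodium tartrate)
Reagents that add atoms: none
Why: i-Bu2AlH reduces both conjugated esters by 1,2-hydride delivery to the allylic diol without conjugate reduction of the tetrasubstituted alkene.

Step 8
Reactants: 12 2-(propan-2-ylidene)propane-1,3-diol
Product: 14 2-(hydroxymethyl)-3-methylbut-2-enyl acetate, via cyclic orthoester 13 (not isolated)
Conditions: MeC(OMe)3, pyridinium p-toluenesulfonate (cat.), CH2Cl2, rt; then H2O, rt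
Reagents that add atoms: trimethyl orthoacetate, COC(C)(OC)OC; water, O
Why: Acid-catalysed orthoester exchange ties the 1,3-diol into cyclic orthoester 13, whose hydrolysis can deliver only one acetyl group per molecule, so mono-acetylation is secured by mechanism and not by statistics.

Step 9
Reactants: 14 2-(hydroxymethyl)-3-methylbut-2-enyl acetate
Product: 15 2-formyl-3-methylbut-2-enyl acetate
Conditions: MnO2, CH2Cl2, rt
Reagents that add atoms: none
Why: MnO2 oxidizes the allylic alcohol selectively to the enal; the acetate is inert and the tetrasubstituted alkene has no geometry to lose.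

Step 10
Reactants: 10 [3,4-bis(triisopropylsilyloxy)phenyl][2,4,6-trihydroxy-3,5-bis(3-methylbut-2-enyl)phenyl]methanone; 15 2-formyl-3-methylbut-2-enyl acetate
Product: 19 3-[3,4-bis(triisopropylsilyloxy)benzoyl]-4-hydroxy-8,8-dimethyl-1,5-bis(3-methylbut-2-enyl)-2,9-dioxobicyclo[3.3.1]non-3-ene-7-carbaldehyde (7-exo; bridgeheads as in the target), via dearomatized acrolein 16 (not isolated), via endo aldehyde 17 (not isolated), via adamantane aldol 18 (not isolated)
Conditions: 15 (1.5 equiv), O-allyl-N-(9-anthracenylmethyl)cinchonidinium bromide (20 mol %), CsOH·H2O, 4 Å MS, CH2Cl2, −50 °C; then solvent switch to THF, KN(SiMe3)2, 65 °C; 1 M HCl quench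
Reagents that add atoms: none
Why: The phenoxide of 10, ion-paired with the cinchonidinium cation, adds through a prenyl-bearing ring carbon to the β,β-dimethyl carbon of 15 and acetate leaves by E1cB (net SN2′), which forms C1–C8 and gives dearomatized acrolein 16; its enolate then attacks the new terminal methylene through the second prenyl-bearing carbon (C5–C6) in a 6-endo-trig Michael closure of ring C1–C9–C5–C6–C7–C8. The closest known reaction is the base-mediated alkylative dearomatization–annulation of 3,5-diprenyl acylphloroglucinols with 2-(acetoxymethyl) enals, including its cinchona phase-transfer variant, applied here to a silyloxy-substituted aroyl group. C1 is set by the chiral cation, which decides on which face of the planar, time-averaged C2v-symmetric anion the first bond forms (the two prenyl-bearing carbons are equivalent, their faces enantiotopic); C5 follows because the three-atom tether can reach the second carbon only on that same face, so the bridge is necessarily cis. C7 is set thermodynamically: endo aldehyde 17 from kinetic protonation is held at low temperature as its aldol with C3 (adamantane aldol 18), and KN(SiMe3)2 at 65 °C should reverse the aldol and epimerize the formyl group through its enolate to the exo (equatorial) position, which cannot re-close onto C3. The step needs C- over O-alkylation, attack by the prenyl-bearing and not the aroyl-bearing carbon, and facial selectivity; the soft, delocalized vinylogous-acid anion with its deactivated acyl-bearing carbon secures the first two and the tight ion pair the third. The bridgeheads cannot scramble during equilibration because they carry no hydrogen and a retro-Michael opening can only re-close under control of the surviving quaternary centre.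

Step 11
Reactants: 19 7-exo aldehyde with free enol
Product: 20 3-[3,4-bis(triisopropylsilyloxy)benzoyl]-4-methoxy-8,8-dimethyl-1,5-bis(3-methylbut-2-enyl)-2,9-dioxobicyclo[3.3.1]non-3-ene-7-carbaldehyde (7-exo; bridgeheads as in the target)
Conditions: TMSCHN2, i-Pr2NEt, MeCN/MeOH, 0 °C to rt
Reagents that add atoms: trimethylsilyldiazomethane, C[Si](C)(C)C=[N+]=[N-]
Why: The acidic β-triketone enol is O-methylated by the diazomethane released from TMSCHN2 by methanol; methylation is expected at the oxygen on C4, remote from the CMe2 group (a C2–O isomer would converge in step 17), and the aldehyde is inert without a Lewis acid.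

Step 12
Reactants: 20 enol methyl ether aldehyde
Product: 21 3-[3,4-bis(triisopropylsilyloxy)benzoyl]-7-(hydroxymethyl)-4-methoxy-8,8-dimethyl-1,5-bis(3-methylbut-2-enyl)bicyclo[3.3.1]non-3-ene-2,9-dione (7-exo; bridgeheads as in the target)
Conditions: NaBH4, MeOH/THF, −20 °C
Reagents that add atoms: none
Why: Borohydride reduction is chemoselective for the aldehyde because the C9 ketone lies between two quaternary carbons and the remaining carbonyls are a vinylogous ester and its conjugated aryl ketone; the exo configuration at C7 is the stable one and is fixed once the aldehyde is gone.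

Step 13
Reactants: 21 primary alcohol
Product: 22 3-[3,4-bis(triisopropylsilyloxy)benzoyl]-7-(iodomethyl)-4-methoxy-8,8-dimethyl-1,5-bis(3-methylbut-2-enyl)bicyclo[3.3.1]non-3-ene-2,9-dione (7-exo; bridgeheads as in the target)
Conditions: I2, PPh3, imidazole, CH2Cl2, 0 °C to rt
Reagents that add atoms: iodine, II
Why: Appel reaction: the alkoxyphosphonium ion is displaced by iodide in an SN2 reaction at the primary carbon, so C7 is not touched, and trisubstituted alkenes survive these conditions.

Step 14
Reactants: 23 5-bromo-2-methylpent-2-ene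
Product: 24 6-methylhept-5-en-1-yne
Conditions: LiC≡CH·H2NCH2CH2NH2 (lithium acetylide–ethylenediamine complex), DMSO, 10 °C to rt
Reagents that add atoms: lithium acetylide–ethylenediamine complex, [Li]C#C.NCCN
Why: SN2 alkylation of lithium acetylide by the primary homoallylic bromide in a dipolar aprotic solvent.

Step 15
Reactants: 24 6-methylhept-5-en-1-yne
Product: 26 (E)-1-iodo-2,6-dimethylhepta-1,5-diene, via alkenylalane 25 (not isolated)
Conditions: Me3Al, Cp2ZrCl2 (25 mol %), CH2Cl2, 0 °C to rt; then I2, THF, −30 °C to 0 °C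
Reagents that add atoms: trimethylaluminium, C[Al](C)C; iodine, II
Why: Zirconium-catalysed carboalumination (Negishi) adds methyl and aluminium syn across the terminal alkyne with aluminium on the terminal carbon (alkenylalane 25), and iodinolysis with retention gives the E iodide; the remote trisubstituted alkene is inert.

Step 16
Reactants: 22 primary iodide; 26 (E)-1-iodo-2,6-dimethylhepta-1,5-diene
Product: 28 3-[3,4-bis(triisopropylsilyloxy)benzoyl]-7-[(2E)-3,7-dimethylocta-2,6-dienyl]-4-methoxy-8,8-dimethyl-1,5-bis(3-methylbut-2-enyl)bicyclo[3.3.1]non-3-ene-2,9-dione (7-exo; bridgeheads as in the target), via alkylzinc iodide 27 (not isolated)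
Conditions: Zn dust (activated with BrCH2CH2Br and Me3SiCl), LiCl, THF, 40 °C; then 26, Pd(PPh3)4 (5 mol %), THF, rt to 50 °C
Reagents that add atoms: none
Why: Zinc inserts into the primary C–I bond to give alkylzinc iodide 27, which tolerates the ketones and the vinylogous ester, and Negishi coupling with 26 at the zerovalent palladium catalyst (oxidative addition, transmetalation, reductive elimination) forms the C1′–C2′ bond with retention of the E geometry and without involvement of C7.

Step 17
Reactants: 28 protected oblongifolin B (enol methyl ether, bis-TIPS catechol)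
Product: 29 3-[3,4-bis(triisopropylsilyloxy)benzoyl]-7-[(2E)-3,7-dimethylocta-2,6-dienyl]-4-hydroxy-8,8-dimethyl-1,5-bis(3-methylbut-2-enyl)bicyclo[3.3.1]non-3-ene-2,9-dione (7-exo; bridgeheads as in the target)
Conditions: LiCl, DMSO, 120 °C; 1 M HCl work-up
Reagents that add atoms: none
Why: Chloride attacks the methyl group of the vinylogous ester in an SN2 dealkylation (Krapcho-type) and releases the stabilized triketone anion; the neutral medium spares the alkenes, and partial loss of silyl groups would be harmless because step 18 removes them.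

Step 18
Reactants: 29 bis-TIPS oblongifolin B
Product: 30 oblongifolin B, (1S,5S,7R)-3-(3,4-dihydroxybenzoyl)-7-[(2E)-3,7-dimethylocta-2,6-dienyl]-4-hydroxy-8,8-dimethyl-1,5-bis(3-methylbut-2-enyl)bicyclo[3.3.1]non-3-ene-2,9-dione
Conditions: Bu4NF, AcOH, THF, 0 °C to rt
Reagents that add atoms: none
Why: Fluoride cleaves both aryl Si–O bonds; the acetic acid buffer keeps catechol and triketone protonated, which avoids catecholate oxidation, and no strong acid is present that could cyclize the enol onto a prenyl group.

**Compound list**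

1 | phloroglucinol (benzene-1,3,5-triol) | Oc1cc(O)cc(O)c1 | starting material
2 | 1,3,5-tris(methoxymethoxy)benzene | COCOc1cc(OCOC)cc(OCOC)c1 | intermediate
3 | 3,4-dihydroxybenzaldehyde | O=Cc1ccc(O)c(O)c1 | starting material
4 | 3,4-bis(triisopropylsilyloxy)benzaldehyde | O=Cc1ccc(O[Si](C(C)C)(C(C)C)C(C)C)c(O[Si](C(C)C)(C(C)C)C(C)C)c1 | intermediate
5 | 2,4,6-tris(methoxymethoxy)phenyllithium | [Li]c1c(OCOC)cc(OCOC)cc1OCOC | intermediate (not isolated)
6 | [3,4-bis(triisopropylsilyloxy)phenyl][2,4,6-tris(methoxymethoxy)phenyl]methanol, racemic | OC(c1c(OCOC)cc(OCOC)cc1OCOC)c1ccc(O[Si](C(C)C)(C(C)C)C(C)C)c(O[Si](C(C)C)(C(C)C)C(C)C)c1 | intermediate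
7 | [3,4-bis(triisopropylsilyloxy)phenyl][2,4,6-tris(methoxymethoxy)phenyl]methanone | O=C(c1c(OCOC)cc(OCOC)cc1OCOC)c1ccc(O[Si](C(C)C)(C(C)C)C(C)C)c(O[Si](C(C)C)(C(C)C)C(C)C)c1 | intermediate
8 | [3,4-bis(triisopropylsilyloxy)phenyl](2,4,6-trihydroxyphenyl)methanone | O=C(c1c(O)cc(O)cc1O)c1ccc(O[Si](C(C)C)(C(C)C)C(C)C)c(O[Si](C(C)C)(C(C)C)C(C)C)c1 | intermediate
9 | prenyl bromide (1-bromo-3-methylbut-2-ene) | CC(C)=CCBr | starting material
10 | [3,4-bis(triisopropylsilyloxy)phenyl][2,4,6-trihydroxy-3,5-bis(3-methylbut-2-enyl)phenyl]methanone | CC(C)=CCc1c(O)c(CC=C(C)C)c(O)c(C(=O)c2ccc(O[Si](C(C)C)(C(C)C)C(C)C)c(O[Si](C(C)C)(C(C)C)C(C)C)c2)c1O | intermediate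
11 | diethyl 2-(propan-2-ylidene)malonate | CCOC(=O)C(=C(C)C)C(=O)OCC | starting material
12 | 2-(propan-2-ylidene)propane-1,3-diol | CC(C)=C(CO)CO | intermediate
13 | 2-methoxy-2-methyl-5-(propan-2-ylidene)-1,3-dioxane (cyclic orthoester) | COC1(C)OCC(=C(C)C)CO1 | intermediate (not isolated)
14 | 2-(hydroxymethyl)-3-methylbut-2-enyl acetate | CC(C)=C(CO)COC(C)=O | intermediate
15 | 2-formyl-3-methylbut-2-enyl acetate | CC(C)=C(C=O)COC(C)=O | intermediate
16 | 2-[3,4-bis(triisopropylsilyloxy)benzoyl]-6-(3-formyl-2-methylbut-3-en-2-yl)-3,5-dihydroxy-4,6-bis(3-methylbut-2-enyl)cyclohexa-2,4-dien-1-one (dearomatized acrolein; quaternary ring carbon is the future C1) | C=C(C=O)C(C)(C)[C@]1(CC=C(C)C)C(=O)C(C(=O)c2ccc(O[Si](C(C)C)(C(C)C)C(C)C)c(O[Si](C(C)C)(C(C)C)C(C)C)c2)=C(O)C(CC=C(C)C)=C1O | intermediate (not isolated)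
17 | 7-endo epimer of aldehyde 19 | O=C[C@H]1C[C@]2(CC=C(C)C)C(=O)[C@@](CC=C(C)C)(C(=O)C(C(=O)c3ccc(O[Si](C(C)C)(C(C)C)C(C)C)c(O[Si](C(C)C)(C(C)C)C(C)C)c3)=C2O)C1(C)C | intermediate (not isolated)
18 | adamantane aldol of 17: 3-aroyl-10-hydroxy-8,8-dimethyl-1,5-diprenyladamantane-2,4,9-trione (bicyclononane numbering kept, C10 joins C3 and C7; carbinol configuration open) | OC1[C@H]2C[C@]3(CC=C(C)C)C(=O)[C@](CC=C(C)C)(C2(C)C)C(=O)[C@@]1(C(=O)c4ccc(O[Si](C(C)C)(C(C)C)C(C)C)c(O[Si](C(C)C)(C(C)C)C(C)C)c4)C3=O | intermediate (not isolated)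
19 | 7-exo aldehyde with free enol (bicyclo[3.3.1]nonane trione) | O=C[C@@H]1C[C@]2(CC=C(C)C)C(=O)[C@@](CC=C(C)C)(C(=O)C(C(=O)c3ccc(O[Si](C(C)C)(C(C)C)C(C)C)c(O[Si](C(C)C)(C(C)C)C(C)C)c3)=C2O)C1(C)C | intermediate
20 | 4-O-methyl enol ether of 19 | O=C[C@@H]1C[C@]2(CC=C(C)C)C(=O)[C@@](CC=C(C)C)(C(=O)C(C(=O)c3ccc(O[Si](C(C)C)(C(C)C)C(C)C)c(O[Si](C(C)C)(C(C)C)C(C)C)c3)=C2OC)C1(C)C | intermediate
21 | 7-exo hydroxymethyl enol methyl ether | OC[C@@H]1C[C@]2(CC=C(C)C)C(=O)[C@@](CC=C(C)C)(C(=O)C(C(=O)c3ccc(O[Si](C(C)C)(C(C)C)C(C)C)c(O[Si](C(C)C)(C(C)C)C(C)C)c3)=C2OC)C1(C)C | intermediate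
22 | 7-exo iodomethyl enol methyl ether | IC[C@@H]1C[C@]2(CC=C(C)C)C(=O)[C@@](CC=C(C)C)(C(=O)C(C(=O)c3ccc(O[Si](C(C)C)(C(C)C)C(C)C)c(O[Si](C(C)C)(C(C)C)C(C)C)c3)=C2OC)C1(C)C | intermediate
23 | 5-bromo-2-methylpent-2-ene | CC(C)=CCCBr | starting material
24 | 6-methylhept-5-en-1-yne | CC(C)=CCCC#C | intermediate
25 | (E)-(2,6-dimethylhepta-1,5-dienyl)dimethylalane | CC(C)=CCC/C(C)=C/[Al](C)C | intermediate (not isolated)
26 | (E)-1-iodo-2,6-dimethylhepta-1,5-diene | CC(C)=CCC/C(C)=C/I | intermediate
27 | alkylzinc iodide from 22 (C7–CH2–ZnI) | I[Zn]C[C@@H]1C[C@]2(CC=C(C)C)C(=O)[C@@](CC=C(C)C)(C(=O)C(C(=O)c3ccc(O[Si](C(C)C)(C(C)C)C(C)C)c(O[Si](C(C)C)(C(C)C)C(C)C)c3)=C2OC)C1(C)C | intermediate (not isolated)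
28 | protected oblongifolin B (4-O-methyl enol ether, bis-TIPS catechol) | CC(C)=CCC/C(C)=C/C[C@@H]1C[C@]2(CC=C(C)C)C(=O)[C@@](CC=C(C)C)(C(=O)C(C(=O)c3ccc(O[Si](C(C)C)(C(C)C)C(C)C)c(O[Si](C(C)C)(C(C)C)C(C)C)c3)=C2OC)C1(C)C | intermediate
29 | bis-TIPS oblongifolin B (free enol) | CC(C)=CCC/C(C)=C/C[C@@H]1C[C@]2(CC=C(C)C)C(=O)[C@@](CC=C(C)C)(C(=O)C(C(=O)c3ccc(O[Si](C(C)C)(C(C)C)C(C)C)c(O[Si](C(C)C)(C(C)C)C(C)C)c3)=C2O)C1(C)C | intermediate
30 | oblongifolin B | CC(C)=CCC/C(C)=C/C[C@@H]1C[C@]2(CC=C(C)C)C(=O)[C@@](CC=C(C)C)(C(=O)C(C(=O)c3ccc(O)c(O)c3)=C2O)C1(C)C | target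

**Count**

Total: 18 steps. Longest linear sequence: 12 steps (steps 1, 3, 4, 5, 6, 10, 11, 12, 13, 16, 17, 18, from phloroglucinol; the branch from 3,4-dihydroxybenzaldehyde is equally long).

**Steps most likely to fail, with fallbacks**

Step 10. What may go wrong is poor facial selectivity in the first C–C bond formation. The ion pair has to tell apart the two faces of a large dianion that now carries a bulky bis-silyloxyaroyl group, so the bicycle may form with low enantiomeric excess. Fallback: optical purity is secured downstream by classical resolution instead of by the catalyst. The fallback sets out from 21 and comes back at 21. Alcohol 21, of whatever enantiomeric excess, would be esterified with (S)-2-methoxy-2-phenylacetic acid (DCC, DMAP, CH2Cl2). This should give the (S)-O-methylmandelate of 21 F1 together with the (S)-O-methylmandelate of the mirror-image alcohol F2. The two are diastereomers and would be separated by chromatography. Methanolysis of F1 (K2CO3, MeOH, 0 °C, at which aryl TIPS ethers should hold) would return enantiopure 21 for step 13.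

Step 16. What may go wrong is sluggish zinc insertion at the β-branched iodide next to the quaternary C8, protonation of the organozinc to the C7 methyl compound, or homocoupling during the palladium stage. Fallback: the preformed organometallic is dropped in favour of a nickel-catalysed reductive cross-electrophile coupling. It sets out from 22 (with 26) and comes back at 28. Both iodides would be combined with NiBr2(MeOCH2CH2OMe) (10 mol %), 4,4′-di-tert-butyl-2,2′-bipyridine and Mn powder in DMA at rt. The alkyl radical from 22 is captured at nickel carrying the alkenyl group, and the alkene geometry should be retained. No new compound is made on the way.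

Step 6. What may go wrong is loss of control over the degree and site of alkylation: O- against C-prenylation, and mono-, geminal di- and tri-prenylation, giving a mixture that is hard to separate. Fallback: the prenyl groups are placed by directed lithiation before the aroyl group is introduced. It sets out from 2 and comes back at 10.
- Aryllithium 5 (n-BuLi, THF, 0 °C) would be alkylated with prenyl bromide 9 to give 2-prenyl-1,3,5-tris(methoxymethoxy)benzene F3.
- A second lithiation between two OMOM groups would give the monoprenyl aryllithium F4, and alkylation with 9 would give 2,4-diprenyl-1,3,5-tris(methoxymethoxy)benzene F5.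
- Lithiation of the last ring position would give the diprenyl aryllithium F6, which adds to aldehyde 4 to give the diprenyl diaryl carbinol F7.
- Dess–Martin oxidation would give the diprenyl tris-MOM benzophenone F8.
- Brief treatment with HCl in MeOH at 0 °C to rt would remove the acetals and deliver 10.

**Further compounds**

F1 | step 10 | (S)-O-methylmandelate of alcohol 21 | CO[C@H](C(=O)OC[C@@H]1C[C@]2(CC=C(C)C)C(=O)[C@@](CC=C(C)C)(C(=O)C(C(=O)c3ccc(O[Si](C(C)C)(C(C)C)C(C)C)c(O[Si](C(C)C)(C(C)C)C(C)C)c3)=C2OC)C1(C)C)c1ccccc1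
F2 | step 10 | (S)-O-methylmandelate of the mirror-image alcohol (enantiomer of 21) | CO[C@H](C(=O)OC[C@H]1C[C@@]2(CC=C(C)C)C(=O)[C@](CC=C(C)C)(C(=O)C(C(=O)c3ccc(O[Si](C(C)C)(C(C)C)C(C)C)c(O[Si](C(C)C)(C(C)C)C(C)C)c3)=C2OC)C1(C)C)c1ccccc1
F0 | step 16 | none | none
F3 | step 6 | 2-(3-methylbut-2-enyl)-1,3,5-tris(methoxymethoxy)benzene | COCOc1cc(OCOC)c(CC=C(C)C)c(OCOC)c1
F4 | step 6 | 3-(3-methylbut-2-enyl)-2,4,6-tris(methoxymethoxy)phenyllithium | [Li]c1c(OCOC)cc(OCOC)c(CC=C(C)C)c1OCOC
F5 | step 6 | 2,4-bis(3-methylbut-2-enyl)-1,3,5-tris(methoxymethoxy)benzene | CC(C)=CCc1c(OCOC)cc(OCOC)c(CC=C(C)C)c1OCOC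
F6 | step 6 | 3,5-bis(3-methylbut-2-enyl)-2,4,6-tris(methoxymethoxy)phenyllithium | [Li]c1c(OCOC)c(CC=C(C)C)c(OCOC)c(CC=C(C)C)c1OCOC
F7 | step 6 | [3,4-bis(triisopropylsilyloxy)phenyl][3,5-bis(3-methylbut-2-enyl)-2,4,6-tris(methoxymethoxy)phenyl]methanol, racemic | OC(c1c(OCOC)c(CC=C(C)C)c(OCOC)c(CC=C(C)C)c1OCOC)c1ccc(O[Si](C(C)C)(C(C)C)C(C)C)c(O[Si](C(C)C)(C(C)C)C(C)C)c1
F8 | step 6 | [3,4-bis(triisopropylsilyloxy)phenyl][3,5-bis(3-methylbut-2-enyl)-2,4,6-tris(methoxymethoxy)phenyl]methanone | O=C(c1c(OCOC)c(CC=C(C)C)c(OCOC)c(CC=C(C)C)c1OCOC)c1ccc(O[Si](C(C)C)(C(C)C)C(C)C)c(O[Si](C(C)C)(C(C)C)C(C)C)c1
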